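**Conventions.** The atom labels C1–C8 of the target skeleton are kept for every intermediate: C1 allyl bridgehead, C2=C3 enol ether, C4 acetoxy carbon, C5 methoxy bridgehead, C6 aryl carbon, C7 methyl carbon, C8 bridging ketone. The names of the bicyclo[3.2.1] compounds use these labels as locants. In the bicyclo[4.2.0] compounds the systematic locants 1, 2, 3, 4, 5, 6, 7, 8 stand for C8, C5, C4, C3, C2, C1, C7, C6. Compound numbers 1–22 are fixed by the steps below.

## Analysis of the target

The target is a bicyclo[3.2.1]oct-2-en-8-one. A six-membered ring (C1, C2, C3, C4, C5, C8) and a five-membered ring (C1, C7, C6, C5, C8) share the bridgeheads C1 and C5 and the one-carbon ketone bridge C8. There are five contiguous stereocentres, (1S,4R,5S,6R,7S). Both bridgeheads are quaternary (allyl on C1, methoxy on C5) and fix each other. On the two-carbon bridge the trimethoxyphenyl group at C6 is endo (turned toward the C2–C4 bridge) and the methyl group at C7 is exo, so the two are trans. The acetoxy group at C4 sits on the face of the three-carbon bridge that looks toward the two-carbon bridge, anti to C8 and on the same side as the aryl ring. The sensitive groups are the enol ether C2=C3(OMe) (acid), the allylic acetate that is also β to the C8 ketone (base), the terminal alkene (no hydrogenation, hydroboration or unselective oxidants) and the electron-rich arene. The synthesis is hard because a ketone that cannot enolise is flanked by two quaternary carbons, and because four ring carbons carry oxygen at three oxidation levels. The strategy rests on one feature: C6 is bonded to C5, next to the C8 carbonyl. Moving C6 back from C5 to C8 turns the five-membered ring into a cyclobutane (C1, C7, C6, C8) fused along C1–C8 to a cyclohexane with oxygen on C8 and a carbonyl at C5, which is the pattern of an enone–alkene photoadduct.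

## Retrosynthetic reasoning

**22 to 21.** The acetyl–oxygen bond at C4 is cut last. The acetate would not survive the enolate and hydride chemistry needed earlier, and its removal leaves the allylic alcohol 21 with all five stereocentres in place.

**21 to 20.** The C4–H bond is cut, leading to enone 20. In 20 one face of the C4 carbonyl lies under the endo aryl group on C6, so a small hydride should enter from the side of the C8 bridge and place the hydroxyl on the aryl side, as required. The forward step must reduce the conjugated C4 ketone and leave the C8 ketone.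

**20 to 15 (through 19 and 17).** The C3 oxygen and the C2=C3 double bond are traced back to a plain C3 methylene next to the C4 ketone of dione 15. The methyl ether 20 comes from diosphenol 19, 19 from the acyloin 17 by oxidation and enolisation toward C2, and 17 from 15 by enolate hydroxylation. In 15 only C3 carries acidic hydrogens, because C5 and C1 are quaternary, so there is no regiochemical question.

**15 to 12 (through 14).** The C4 ketone is taken back to the alcohol 14, and then the skeletal bond C5–C6 is cut with C6 returned to C8. This is the only ring bond whose 1,2-relocation gives a photoadduct pattern with a heteroatom on the migration terminus. C5 carries a methoxy group that can stabilise a cation, whereas C1 has none. The precursor is the methyl enol ether 12. The forward step has to deliver oxygen to C4, make C5 electron-deficient with its methoxy group already attached, and let C6 migrate with retention, in preference to C1 or a hydrogen on C4.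

**12 to 10.** The enol ether is taken back to ketone 10. Only C4 is enolisable in 10, so the forward step has to solve O- against C-methylation and nothing else.

**10 to 6 and 9.** The cyclobutane bonds C1–C7 and C6–C8 are cut together. This gives two simple components, enone 6 and alkene 9, and accounts for one ring, two skeletal bonds and four stereocentres. The forward step must control regiochemistry, the cis ring fusion, the trans aryl/methyl relation with the aryl group on the carbonyl side, and the absolute configuration.

**6 to 1 and 2 (through 5 and 3); 9 to 7 and 8.** The silyl group of 6 is removed to give diosphenol 5. The C3–allyl bond of 5 is moved back to oxygen, giving allyl enol ether 3, which comes from dione 1 and halide 2. Alkene 9 is cut at the aryl–alkenyl bond into bromide 7 and alkenylboronate 8, which fixes the E geometry.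

## Alternatives that were turned down

**Alternative 1:** Reductive Nazarov cyclisation. The disconnection is the C6–C7 bond of the five-membered ring. The precursor is the cross-conjugated dienone A1, in which methyl and aryl are both trans to the carbonyl carbon. In the forward step BF3·OEt2, or Cu(OTf)2 with a chiral bis(oxazoline) ligand, brings about conrotatory closure, and Et3SiH delivers hydride to C5 of the oxyallyl cation. The product is the triethylsilyl enol ether A2, with C1=C8 as the enol double bond.
- For: the trans aryl/methyl relation follows from orbital symmetry, which is more secure than a diradical ring closure. The α-methoxy dienone can chelate a chiral Lewis acid, so absolute control has closer precedent than in the chosen route. On both points this alternative is stronger.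
- Against: A2 is monocyclic. Both quaternary bridgeheads and the whole C2–C3–C4 bridge with its three functionalised carbons are still missing, and they would have to come from an α,α'-annulation with an oxygenated three-carbon unit. The C5 centre set by the hydride is destroyed again on enolisation, and hydride capture at C5 rather than C1 is not assured.
- Comparison: the chosen strategy offers the complete carbon skeleton, including both bridgeheads, after two C–C bond-forming operations from two simple components.

**Alternative 2:** Conjugate arylation relayed into a bridging Mukaiyama aldol. The disconnections are the C6–aryl bond and the C4–C5 bond. The precursors are the cyclopentenone aldehyde A3 and the arylzinc chloride A4. In the forward step [RhCl(C2H4)2]2 with BINAP adds the aryl group to C6 in the presence of Me3SiCl, and BF3·OEt2 then makes the C5=C8 silyl enol ether attack the aldehyde carbon C4. The product is the deacetyl target A5, which is identical with 21.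
- For: the key step ends one acetylation from the target. All oxidation levels are carried in, and the aryl group enters anti to the C7 methyl group. In step economy after the key step this alternative is clearly stronger.
- Against: the difficulty is moved into A3. It needs a quaternary C1 next to the C7 stereocentre, and its 2-methoxy enal arm must have C1 and the formyl carbon cis. The aryl–rhodium species can also add to the aldehyde or to the enal. The conjugated, donor-substituted aldehyde is a weak electrophile, and the C4 configuration arises in a bridged transition state of uncertain preference.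
- Comparison: the chosen strategy starts from a precursor made in three reliable steps and keeps the risk in one step, at the price of a longer endgame.

**Alternative 3:** Masked ortho-quinone Diels–Alder, then α-ketol shift. The disconnections are C1–C7 and a temporary C4–C6 bond. The precursors are the masked ortho-benzoquinone A6 (C5 ketone, C8 dimethyl ketal, diene C4=C3–C2=C1) and alkene 9. The forward step is a cycloaddition to the bicyclo[2.2.2]octenone A7. Desilylation and an α-ketol shift of C6 from C4 to C5 would follow.
- For: the concerted six-membered transition state transmits the alkene geometry and favours the endo aryl group. The polarity of the dienone matches the needed regiochemistry. After the shift the C2=C3(OMe)–C4=O unit is already present, so the C3 oxidation sequence of the chosen route is not needed. On diastereocontrol and oxidation-state economy this alternative is stronger.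
- Against: A6 is a fully substituted, electron-rich dienone whose phenol precursor needs a multistep arene synthesis. Such dienones dimerise, and a 1,2-disubstituted styrene would have to create two quaternary bridgeheads. No dependable catalytic enantioselective version exists. The α-ketol shift from bicyclo[2.2.2] to bicyclo[3.2.1] has little driving force and leaves a tertiary C5 hydroxyl that still has to be methylated.
- Comparison: in the chosen strategy the shift is driven by the opening of a four-membered ring, ends irreversibly with loss of the silyl group and delivers the C5 methoxy group directly.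

Key step: step 5

Assumption: the sense of induction of the AlBr3-activated oxazaborolidine on a 2-silyloxy enone cannot be read from α-unsubstituted models; the route is written for the enantiomer of the prolinol-derived catalyst that proves to give adduct 10.

## Route

Step 1
Reactants: 1 cyclohexane-1,2-dione; 2 allyl bromide
Product: 3 2-(prop-2-en-1-yloxy)cyclohex-2-en-1-one
Conditions: K2CO3, acetone, reflux
Reagents that add atoms: none
Why: Williamson-type O-alkylation of the enol (diosphenol) form of 1 under weakly basic conditions; any C-allylated material is the dione 4 that step 2 produces anyway, so both modes of alkylation converge.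

Step 2
Reactants: 3 2-(prop-2-en-1-yloxy)cyclohex-2-en-1-one
Product: 5 2-hydroxy-3-(prop-2-en-1-yl)cyclohex-2-en-1-one, via 3-(prop-2-en-1-yl)cyclohexane-1,2-dione 4 (not isolated)
Conditions: o-dichlorobenzene, 180 °C
Reagents that add atoms: none
Why: Claisen rearrangement ([3,3]-sigmatropic shift) of the allyl enol ether carries the allyl group to the enol carbon; the 1,2-dione 4 then enolises to the more substituted, conjugated diosphenol 5.

Step 3
Reactants: 5 2-hydroxy-3-(prop-2-en-1-yl)cyclohex-2-en-1-one
Product: 6 2-(tert-butyldimethylsilyloxy)-3-(prop-2-en-1-yl)cyclohex-2-en-1-one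
Conditions: TBSCl, imidazole, DMF, 23 °C
Reagents that add atoms: tert-butyldimethylsilyl chloride, CC(C)(C)[Si](C)(C)Cl
Why: Silylation of the acidic enol hydroxyl; the tetrasubstituted enol double bond is already in place, so the silyl group fixes the 2-silyloxy enone needed for the photochemical step.

Step 4
Reactants: 7 5-bromo-1,2,3-trimethoxybenzene; 8 (E)-4,4,5,5-tetramethyl-2-(prop-1-en-1-yl)-1,3,2-dioxaborolane
Product: 9 (E)-isoelemicin (1,2,3-trimethoxy-5-[(E)-prop-1-en-1-yl]benzene)
Conditions: Pd(PPh3)4 (3 mol %), K2CO3, dioxane/H2O, 90 °C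
Reagents that add atoms: none
Why: Suzuki–Miyaura coupling; transmetallation and reductive elimination retain the alkene geometry, so the E isomer is obtained without an isomerisation step.

Step 5
Reactants: 6 2-(tert-butyldimethylsilyloxy)-3-(prop-2-en-1-yl)cyclohex-2-en-1-one; 9 (E)-isoelemicin
Product: 10 (1R,6S,7S,8R)-1-(tert-butyldimethylsilyloxy)-7-methyl-6-(prop-2-en-1-yl)-8-(3,4,5-trimethoxyphenyl)bicyclo[4.2.0]octan-2-one
Conditions: 9 (5 equiv), AlBr3-activated 3,3-diphenyl-1-(2,4,6-trifluorophenyl)tetrahydro-1H,3H-pyrrolo[1,2-c][1,3,2]oxazaborole (50 mol %, of the handedness that delivers 10), CH2Cl2, −75 °C, hν (366 nm)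
Reagents that add atoms: none
Why: Proposed new method: the closest known reaction type is the enantioselective intermolecular [2+2] photocycloaddition of cyclic enones with alkenes under AlBr3-activated oxazaborolidine catalysis, known for α-unsubstituted enones and simple alkenes but not for a 2-silyloxy enone with an aryl alkene. The boron centre binds the carbonyl oxygen of 6 and shifts its absorption to longer wavelength, so that 366 nm light excites mainly the chiral complex; after intersystem crossing the triplet bonds from the β-carbon C1 to the methyl-bearing carbon C7 of 9. This choice of termini gives the best 1,4-diradical, benzylic at C6 and stabilised by both the carbonyl and the silyloxy group at C8, which secures the regiochemistry (C1–C7 and C6–C8). The four-membered ring then closes stepwise, by spin inversion and radical–radical combination between C6 and C8, not by a concerted process. C1: the catalyst is expected to cover one face of the bound enone so that C7 adds to the Re face of C1 (C8 > allyl > C2). C8: the two-atom tether lets C6 reach only the face of the enoxyl radical on which the C1–C7 bond lies, which gives the cis ring fusion; a trans-fused adduct from a twisted triplet could not be epimerised at these quaternary centres and would have to be separated. C6 and C7: the diradical can rotate and revert before it closes, so the alkene geometry is not transmitted and closure should go through the least crowded arrangement, with aryl trans to methyl, aryl beside the flat C5 carbonyl carbon and not the silyloxy group, and methyl on the convex face beside the allyl group. The step therefore needs regio-, diastereo- and enantioselectivity; the first rests on radical stabilisation, the second on sterics at ring closure (the weakest point) and the third on the catalyst.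

Step 6
Reactants: 10 (1R,6S,7S,8R)-1-(tert-butyldimethylsilyloxy)-7-methyl-6-(prop-2-en-1-yl)-8-(3,4,5-trimethoxyphenyl)bicyclo[4.2.0]octan-2-one
Product: 12 (1R,6S,7S,8R)-1-(tert-butyldimethylsilyloxy)-2-methoxy-7-methyl-6-(prop-2-en-1-yl)-8-(3,4,5-trimethoxyphenyl)bicyclo[4.2.0]oct-2-ene, via potassium enolate 11 (not isolated)
Conditions: KHMDS, 18-crown-6, THF, −78 °C; MeOTf, −78 to 0 °C
Reagents that add atoms: methyl trifluoromethanesulfonate, COS(=O)(=O)C(F)(F)F
Why: O-alkylation of an enolate; only C4 carries α-hydrogens (C8 is quaternary), so a single enolate forms, and a crown-separated potassium enolate should react with the hard triflate mainly at oxygen. No stereocentre is touched.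

Step 7
Reactants: 12 (1R,6S,7S,8R)-1-(tert-butyldimethylsilyloxy)-2-methoxy-7-methyl-6-(prop-2-en-1-yl)-8-(3,4,5-trimethoxyphenyl)bicyclo[4.2.0]oct-2-ene
Product: 14 (1S,4S,5S,6R,7S)-4-hydroxy-5-methoxy-7-methyl-1-(prop-2-en-1-yl)-6-(3,4,5-trimethoxyphenyl)bicyclo[3.2.1]octan-8-one, via epoxy ether 13 (not isolated)
Conditions: DMDO, acetone/CH2Cl2, −78 to −20 °C; concentrate; BF3·OEt2, CH2Cl2, −78 °C; aq NaHCO3
Reagents that add atoms: dimethyldioxirane, CC1(C)OO1
Why: Epoxidation of the electron-rich enol ether, far faster than that of the terminal alkene, gives the 2,3-epoxy silyl ether 13; the Lewis acid opens it at C5 to a methoxy-stabilised cation, and the cyclobutane bond C8–C6, exocyclic to the six-membered ring and anti to the departing oxygen, migrates with retention at C6 (semipinacol rearrangement with ring expansion of a 1-silyloxycyclobutane), driven by release of four-ring strain. The silyloxy cation left at C8 collapses to the ketone by loss of the silyl group as fluoride, and C5 is fixed as a bridgehead. The C4 configuration (oxygen expected anti to C6) is of no consequence because step 8 removes it.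

Step 8
Reactants: 14 (1S,4S,5S,6R,7S)-4-hydroxy-5-methoxy-7-methyl-1-(prop-2-en-1-yl)-6-(3,4,5-trimethoxyphenyl)bicyclo[3.2.1]octan-8-one
Product: 15 (1S,5S,6R,7S)-5-methoxy-7-methyl-1-(prop-2-en-1-yl)-6-(3,4,5-trimethoxyphenyl)bicyclo[3.2.1]octane-4,8-dione
Conditions: Dess–Martin periodinane, CH2Cl2, 0 to 23 °C
Reagents that add atoms: none
Why: Dess–Martin oxidation of the secondary alcohol under non-basic conditions, which spares the non-enolisable 1,3-dione from retro-Claisen cleavage and leaves the alkene and the arene untouched.

Step 9
Reactants: 15 (1S,5S,6R,7S)-5-methoxy-7-methyl-1-(prop-2-en-1-yl)-6-(3,4,5-trimethoxyphenyl)bicyclo[3.2.1]octane-4,8-dione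
Product: 17 (1R,5R,6R,7S)-3-hydroxy-5-methoxy-7-methyl-1-(prop-2-en-1-yl)-6-(3,4,5-trimethoxyphenyl)bicyclo[3.2.1]octane-4,8-dione (C3 epimers), via potassium enolate 16 (not isolated)
Conditions: KHMDS, THF, −78 °C; 2-(phenylsulfonyl)-3-phenyloxaziridine, −78 °C; AcOH
Reagents that add atoms: 2-(phenylsulfonyl)-3-phenyloxaziridine, O=S(=O)(c1ccccc1)N1OC1c1ccccc1
Why: Davis α-hydroxylation of a ketone enolate; C3 is the only enolisable position because C5 and C1 are quaternary, and the non-nucleophilic amide base does not attack the 1,3-dione. The new C3 centre is removed in step 10, so its configuration does not matter.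

Step 10
Reactants: 17 (1R,5R,6R,7S)-3-hydroxy-5-methoxy-7-methyl-1-(prop-2-en-1-yl)-6-(3,4,5-trimethoxyphenyl)bicyclo[3.2.1]octane-4,8-dione
Product: 19 (1S,5R,6R,7S)-3-hydroxy-5-methoxy-7-methyl-1-(prop-2-en-1-yl)-6-(3,4,5-trimethoxyphenyl)bicyclo[3.2.1]oct-2-ene-4,8-dione, via 3,4,8-trione 18 (not isolated)
Conditions: Dess–Martin periodinane, CH2Cl2, 23 °C
Reagents that add atoms: none
Why: Oxidation of the acyloin to the 1,2-dione, which enolises toward C2, the only neighbouring carbon with hydrogens and not a bridgehead, to give the diosphenol.

Step 11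
Reactants: 19 (1S,5R,6R,7S)-3-hydroxy-5-methoxy-7-methyl-1-(prop-2-en-1-yl)-6-(3,4,5-trimethoxyphenyl)bicyclo[3.2.1]oct-2-ene-4,8-dione
Product: 20 (1S,5R,6R,7S)-3,5-dimethoxy-7-methyl-1-(prop-2-en-1-yl)-6-(3,4,5-trimethoxyphenyl)bicyclo[3.2.1]oct-2-ene-4,8-dione
Conditions: Me2SO4, K2CO3, acetone, 50 °C
Reagents that add atoms: dimethyl sulfate, COS(=O)(=O)OC
Why: O-methylation of the acidic diosphenol with a hard methylating agent and a mild, non-nucleophilic base; anhydrous carbonate avoids alkoxide, which could cleave the 1,3-dione.

Step 12
Reactants: 20 (1S,5R,6R,7S)-3,5-dimethoxy-7-methyl-1-(prop-2-en-1-yl)-6-(3,4,5-trimethoxyphenyl)bicyclo[3.2.1]oct-2-ene-4,8-dione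
Product: 21 (1S,4R,5S,6R,7S)-4-hydroxy-3,5-dimethoxy-7-methyl-1-(prop-2-en-1-yl)-6-(3,4,5-trimethoxyphenyl)bicyclo[3.2.1]oct-2-en-8-one
Conditions: NaBH4, CeCl3·7H2O, MeOH, −78 °C
Reagents that add atoms: none
Why: Luche reduction, a 1,2-reduction that prefers the conjugated ketone over the saturated C8 ketone, which in addition lies between two quaternary carbons. The face of the C4 carbonyl turned toward the two-carbon bridge is covered by the endo aryl group, so hydride should enter from the side of the C8 bridge and place the hydroxyl on the aryl side (4R).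

Step 13
Reactants: 21 (1S,4R,5S,6R,7S)-4-hydroxy-3,5-dimethoxy-7-methyl-1-(prop-2-en-1-yl)-6-(3,4,5-trimethoxyphenyl)bicyclo[3.2.1]oct-2-en-8-one
Product: 22 (1S,4R,5S,6R,7S)-3,5-dimethoxy-7-methyl-8-oxo-1-(prop-2-en-1-yl)-6-(3,4,5-trimethoxyphenyl)bicyclo[3.2.1]oct-2-en-4-yl acetate
Conditions: Ac2O, pyridine, DMAP (cat.), CH2Cl2, 23 °C
Reagents that add atoms: acetic anhydride, CC(=O)OC(C)=O
Why: DMAP-catalysed acylation of the hindered secondary alcohol; the conditions are non-acidic, so the enol ether survives, and no stereocentre is touched.

## Compound list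

1 | cyclohexane-1,2-dione | O=C1CCCCC1=O | starting material
2 | allyl bromide | C=CCBr | starting material
3 | 2-(prop-2-en-1-yloxy)cyclohex-2-en-1-one | C=CCOC1=CCCCC1=O | intermediate
4 | 3-(prop-2-en-1-yl)cyclohexane-1,2-dione (racemic keto tautomer, not isolated) | C=CCC1CCCC(=O)C1=O | intermediate
5 | 2-hydroxy-3-(prop-2-en-1-yl)cyclohex-2-en-1-one | C=CCC1=C(O)C(=O)CCC1 | intermediate
6 | 2-(tert-butyldimethylsilyloxy)-3-(prop-2-en-1-yl)cyclohex-2-en-1-one | C=CCC1=C(O[Si](C)(C)C(C)(C)C)C(=O)CCC1 | intermediate
7 | 5-bromo-1,2,3-trimethoxybenzene | COc1cc(Br)cc(OC)c1OC | starting material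
8 | (E)-4,4,5,5-tetramethyl-2-(prop-1-en-1-yl)-1,3,2-dioxaborolane | C/C=C/B1OC(C)(C)C(C)(C)O1 | starting material
9 | (E)-isoelemicin, 1,2,3-trimethoxy-5-[(E)-prop-1-en-1-yl]benzene | C/C=C/c1cc(OC)c(OC)c(OC)c1 | intermediate
10 | (1R,6S,7S,8R)-1-(tert-butyldimethylsilyloxy)-7-methyl-6-(prop-2-en-1-yl)-8-(3,4,5-trimethoxyphenyl)bicyclo[4.2.0]octan-2-one (cis-fused; aryl endo and trans to silyloxy; methyl exo, cis to allyl) | C=CC[C@]12CCCC(=O)[C@@]1(O[Si](C)(C)C(C)(C)C)[C@@H](c1cc(OC)c(OC)c(OC)c1)[C@@H]2C | intermediate
11 | potassium enolate of 10 (C4=C5, not isolated) | C=CC[C@]12CCC=C([O-])[C@@]1(O[Si](C)(C)C(C)(C)C)[C@@H](c1cc(OC)c(OC)c(OC)c1)[C@@H]2C.[K+] | intermediate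
12 | (1R,6S,7S,8R)-1-(tert-butyldimethylsilyloxy)-2-methoxy-7-methyl-6-(prop-2-en-1-yl)-8-(3,4,5-trimethoxyphenyl)bicyclo[4.2.0]oct-2-ene | C=CC[C@]12CCC=C(OC)[C@@]1(O[Si](C)(C)C(C)(C)C)[C@@H](c1cc(OC)c(OC)c(OC)c1)[C@@H]2C | intermediate
13 | 2,3-epoxide of 12, oxirane oxygen on the face of the six-membered ring that bears the silyloxy group (not isolated) | C=CC[C@]12CC[C@@H]3O[C@]3(OC)[C@@]1(O[Si](C)(C)C(C)(C)C)[C@@H](c1cc(OC)c(OC)c(OC)c1)[C@@H]2C | intermediate
14 | (1S,4S,5S,6R,7S)-4-hydroxy-5-methoxy-7-methyl-1-(prop-2-en-1-yl)-6-(3,4,5-trimethoxyphenyl)bicyclo[3.2.1]octan-8-one (hydroxyl syn to C8) | C=CC[C@]12CC[C@H](O)[C@](OC)(C1=O)[C@@H](c1cc(OC)c(OC)c(OC)c1)[C@@H]2C | intermediate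
15 | (1S,5S,6R,7S)-5-methoxy-7-methyl-1-(prop-2-en-1-yl)-6-(3,4,5-trimethoxyphenyl)bicyclo[3.2.1]octane-4,8-dione | C=CC[C@]12CCC(=O)[C@](OC)(C1=O)[C@@H](c1cc(OC)c(OC)c(OC)c1)[C@@H]2C | intermediate
16 | potassium enolate of 15 (C3=C4, not isolated) | C=CC[C@]12CC=C([O-])[C@](OC)(C1=O)[C@@H](c1cc(OC)c(OC)c(OC)c1)[C@@H]2C.[K+] | intermediate
17 | (1R,5R,6R,7S)-3-hydroxy-5-methoxy-7-methyl-1-(prop-2-en-1-yl)-6-(3,4,5-trimethoxyphenyl)bicyclo[3.2.1]octane-4,8-dione (C3 epimers, used together) | C=CC[C@]12CC(O)C(=O)[C@](OC)(C1=O)[C@@H](c1cc(OC)c(OC)c(OC)c1)[C@@H]2C | intermediate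
18 | (1R,5R,6R,7S)-5-methoxy-7-methyl-1-(prop-2-en-1-yl)-6-(3,4,5-trimethoxyphenyl)bicyclo[3.2.1]octane-3,4,8-trione (not isolated) | C=CC[C@]12CC(=O)C(=O)[C@](OC)(C1=O)[C@@H](c1cc(OC)c(OC)c(OC)c1)[C@@H]2C | intermediate
19 | (1S,5R,6R,7S)-3-hydroxy-5-methoxy-7-methyl-1-(prop-2-en-1-yl)-6-(3,4,5-trimethoxyphenyl)bicyclo[3.2.1]oct-2-ene-4,8-dione | C=CC[C@]12C=C(O)C(=O)[C@](OC)(C1=O)[C@@H](c1cc(OC)c(OC)c(OC)c1)[C@@H]2C | intermediate
20 | (1S,5R,6R,7S)-3,5-dimethoxy-7-methyl-1-(prop-2-en-1-yl)-6-(3,4,5-trimethoxyphenyl)bicyclo[3.2.1]oct-2-ene-4,8-dione | C=CC[C@]12C=C(OC)C(=O)[C@](OC)(C1=O)[C@@H](c1cc(OC)c(OC)c(OC)c1)[C@@H]2C | intermediate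
21 | (1S,4R,5S,6R,7S)-4-hydroxy-3,5-dimethoxy-7-methyl-1-(prop-2-en-1-yl)-6-(3,4,5-trimethoxyphenyl)bicyclo[3.2.1]oct-2-en-8-one | C=CC[C@]12C=C(OC)[C@@H](O)[C@](OC)(C1=O)[C@@H](c1cc(OC)c(OC)c(OC)c1)[C@@H]2C | intermediate
22 | (1S,4R,5S,6R,7S)-3,5-dimethoxy-7-methyl-8-oxo-1-(prop-2-en-1-yl)-6-(3,4,5-trimethoxyphenyl)bicyclo[3.2.1]oct-2-en-4-yl acetate (CNP0181407.1) | C=CC[C@]12C=C(OC)[C@@H](OC(C)=O)[C@](OC)(C1=O)[C@@H](c1cc(OC)c(OC)c(OC)c1)[C@@H]2C | target

## Step count and least certain steps

Total: 13 steps. Longest linear sequence: 12 steps (1 to 22 through steps 1–3 and 5–13); step 4 is a one-step side branch.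

**Step 5 (key step).** The most likely failure is weak or absent asymmetric induction together with slow turnover: the 2-silyloxy group removes the α-hydrogen contact on which the known catalyst binding relies and crowds the carbonyl group, so uncatalysed background cycloaddition may dominate. Other processes to watch are:
- energy transfer from the triplet enone to 9, which wastes light in E/Z isomerisation;
- closure to trans-fused or aryl-exo diastereomers;
- di-π-methane-type reaction of the 1,4-diene unit of 6;
- Lewis-acid cleavage of the silyl enol ether.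

Fallback: setting out from 6 and 9, irradiation without any Lewis acid (350 nm, CH2Cl2, −20 °C) is an ordinary enone–alkene photocycloaddition. It should give the racemate, that is 10 together with its mirror image (1S,6R,7R,8S)-1-(tert-butyldimethylsilyloxy)-7-methyl-6-(prop-2-en-1-yl)-8-(3,4,5-trimethoxyphenyl)bicyclo[4.2.0]octan-2-one F1. Preparative chromatography on a cellulose tris(3,5-dimethylphenylcarbamate) phase separates the two, and the route is rejoined at 10.

**Step 7.** The cation at C5 has two oxygenated neighbours. The processes that may compete with the C6 shift are a hydride shift from C4 (Meinwald-type, giving a C4 ketone with hydrogen on C5), capture of the cation by adventitious water before migration, and migration of the ring-fusion carbon C1 instead of C6. Fallback: setting out from 12, the epoxidation is run in methanol (DMDO, MeOH/CH2Cl2, −40 °C), so that the cation is intercepted on purpose as the α-hydroxy dimethyl ketal F2 (the 2,2-dimethoxy-3-hydroxy analogue of 10, C4 epimers). Dess–Martin oxidation gives the keto ketal, 1-(tert-butyldimethylsilyloxy)-2,2-dimethoxy-7-methyl-6-(prop-2-en-1-yl)-8-(3,4,5-trimethoxyphenyl)bicyclo[4.2.0]octan-3-one F3. Ionisation of one methoxy group with TMSOTf (CH2Cl2, −78 to −20 °C) regenerates the C5 cation reversibly under anhydrous conditions. C4 now carries neither hydrogen nor a donor oxygen, so only the C8 side can migrate. The product is 15, where the route is rejoined; step 8 is then not needed.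

**Step 6.** C-methylation at C4 may compete with O-methylation, because simple ketone enolates are not reliably O-selective even with hard electrophiles. Fallback: setting out from 10, the enolate is hydroxylated instead (KHMDS; 2-(phenylsulfonyl)-3-phenyloxaziridine), where O- against C-selectivity does not arise, to give the α-hydroxy ketone F4 (the 3-hydroxy derivative of 10). The sequence then runs as follows:
- Dess–Martin oxidation gives the 2,3-dione, present as its enol, the diosphenol F5.
- Bu4NF buffered with AcOH removes the silyl group to give the tertiary alcohol F6.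
- BF3·OEt2 (CH2Cl2, 0 °C) brings about an α-ketol rearrangement, in which C6 moves from C8 to C5 with release of four-ring strain, to give (1S,5S,6R,7S)-5-hydroxy-7-methyl-1-(prop-2-en-1-yl)-6-(3,4,5-trimethoxyphenyl)bicyclo[3.2.1]octane-4,8-dione F7.
- Methylation of the tertiary hydroxyl (MeOTf, 2,6-di-tert-butyl-4-methylpyridine, CH2Cl2) returns to the route at 15.

**Step 12.** Hydride attack on the strained bridging C8 ketone may compete with attack at C4, or delivery to C4 may be less face-selective than the shielding by the aryl group suggests. Fallback: setting out from 20, the task is handed to a reagent. A Corey–Bakshi–Shibata reduction with (S)- or (R)-1-methyl-3,3-diphenyltetrahydro-1H,3H-pyrrolo[1,2-c][1,3,2]oxazaborole and catecholborane (toluene, −78 °C; these conditions do not hydroborate the allyl group) is used. The catalyst enantiomer is chosen so that its preferred hydride trajectory is the face syn to C8. The bulky catalyst–borane complex should also discriminate against the doubly neopentyl C8 ketone. The product is 21 directly, and no new compound is formed.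

## Further compounds

F1 | step 5 | (1S,6R,7R,8S)-1-(tert-butyldimethylsilyloxy)-7-methyl-6-(prop-2-en-1-yl)-8-(3,4,5-trimethoxyphenyl)bicyclo[4.2.0]octan-2-one (enantiomer of 10) | C=CC[C@@]12CCCC(=O)[C@]1(O[Si](C)(C)C(C)(C)C)[C@H](c1cc(OC)c(OC)c(OC)c1)[C@H]2C
F2 | step 7 | 1-(tert-butyldimethylsilyloxy)-2,2-dimethoxy-7-methyl-6-(prop-2-en-1-yl)-8-(3,4,5-trimethoxyphenyl)bicyclo[4.2.0]octan-3-ol (ring centres as in 10, C4 epimers) | C=CC[C@]12CCC(O)C(OC)(OC)[C@@]1(O[Si](C)(C)C(C)(C)C)[C@@H](c1cc(OC)c(OC)c(OC)c1)[C@@H]2C
F3 | step 7 | 1-(tert-butyldimethylsilyloxy)-2,2-dimethoxy-7-methyl-6-(prop-2-en-1-yl)-8-(3,4,5-trimethoxyphenyl)bicyclo[4.2.0]octan-3-one (ring centres as in 10) | C=CC[C@]12CCC(=O)C(OC)(OC)[C@@]1(O[Si](C)(C)C(C)(C)C)[C@@H](c1cc(OC)c(OC)c(OC)c1)[C@@H]2C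
F4 | step 6 | 1-(tert-butyldimethylsilyloxy)-3-hydroxy-7-methyl-6-(prop-2-en-1-yl)-8-(3,4,5-trimethoxyphenyl)bicyclo[4.2.0]octan-2-one (ring centres as in 10, C4 epimers) | C=CC[C@]12CCC(O)C(=O)[C@@]1(O[Si](C)(C)C(C)(C)C)[C@@H](c1cc(OC)c(OC)c(OC)c1)[C@@H]2C
F5 | step 6 | 1-(tert-butyldimethylsilyloxy)-3-hydroxy-7-methyl-6-(prop-2-en-1-yl)-8-(3,4,5-trimethoxyphenyl)bicyclo[4.2.0]oct-3-en-2-one (diosphenol, ring centres as in 10) | C=CC[C@]12CC=C(O)C(=O)[C@@]1(O[Si](C)(C)C(C)(C)C)[C@@H](c1cc(OC)c(OC)c(OC)c1)[C@@H]2C
F6 | step 6 | 1,3-dihydroxy-7-methyl-6-(prop-2-en-1-yl)-8-(3,4,5-trimethoxyphenyl)bicyclo[4.2.0]oct-3-en-2-one (ring centres as in 10) | C=CC[C@]12CC=C(O)C(=O)[C@@]1(O)[C@@H](c1cc(OC)c(OC)c(OC)c1)[C@@H]2C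
F7 | step 6 | (1S,5S,6R,7S)-5-hydroxy-7-methyl-1-(prop-2-en-1-yl)-6-(3,4,5-trimethoxyphenyl)bicyclo[3.2.1]octane-4,8-dione | C=CC[C@]12CCC(=O)[C@](O)(C1=O)[C@@H](c1cc(OC)c(OC)c(OC)c1)[C@@H]2C
F0 | step 12 | none | none
A1 | alternative 1 | 4-allyl-2-methoxy-1-(3,4,5-trimethoxyphenyl)hexa-1,4-dien-3-one, aryl and methyl both trans to the carbonyl carbon | C/C=C(CC=C)/C(=O)/C(OC)=C/c1cc(OC)c(OC)c(OC)c1
A2 | alternative 1 | triethylsilyl enol ether of 2-allyl-5-methoxy-3-methyl-4-(3,4,5-trimethoxyphenyl)cyclopentan-1-one | C=CCC1=C(O[Si](CC)(CC)CC)[C@@H](OC)[C@@H](c2cc(OC)c(OC)c(OC)c2)[C@@H]1C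
A3 | alternative 2 | 5-allyl-2-methoxy-4-methyl-5-(2-methoxy-3-oxoprop-1-en-1-yl)cyclopent-2-en-1-one, C1 and C7 as in the target, C1 and the formyl carbon cis | C=CC[C@@]1(/C=C(\C=O)OC)[C@@H](C)C=C(OC)C1=O
A4 | alternative 2 | (3,4,5-trimethoxyphenyl)zinc chloride | COc1cc([Zn]Cl)cc(OC)c1OC
A5 | alternative 2 | deacetyl target (C4 alcohol), identical with 21 | C=CC[C@]12C=C(OC)[C@@H](O)[C@](OC)(C1=O)[C@@H](c1cc(OC)c(OC)c(OC)c1)[C@@H]2C
A6 | alternative 3 | 4-allyl-2-(tert-butyldimethylsilyloxy)-3,5,5... masked ortho-benzoquinone: 5-allyl-2-(tert-butyldimethylsilyloxy)-3,6,6-trimethoxycyclohexa-2,4-dien-1-one | C=CCC1=CC(OC)=C(O[Si](C)(C)C(C)(C)C)C(=O)C1(OC)OC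
A7 | alternative 3 | endo-aryl bicyclo[2.2.2]oct-5-en-2-one adduct with bridgehead silyloxy group (bridgeheads C1 allyl and C4 silyloxy; bridges C2=C3(OMe), C5(=O)–C8(OMe)2, C6(aryl)–C7(methyl)) | C=CC[C@]12C=C(OC)[C@](O[Si](C)(C)C(C)(C)C)(C(=O)C1(OC)OC)[C@@H](c1cc(OC)c(OC)c(OC)c1)[C@@H]2C
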